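**Retrosynthetic overview**
- The target comes from an all-trans 4-aroyl-2-aryl-oxolane-3-carbaldehyde by aldehyde-only reduction and removal of two aryl acetates.
- The oxolane comes from a 7→5 ring contraction of a 5-aroyl-2-aryl-4,5-dihydro-1,3-dioxepin: an acid-triggered ionic 1,3 O-to-C shift that forms the C2–C3 bond. A chiral phosphate sets C2; C3 and C4 are then equilibrated.
- The vinyl acetal comes from carbonylative Heck aroylation (aryl iodide + CO) of a 2-aryl-4,7-dihydro-1,3-dioxepin.
- The dioxepin comes from an aryl aldehyde and cis-2-butene-1,4-diol; both aryl units come from catechol via 2-methoxyphenyl acetate (formylation or iodination para to OMe).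
- Ring order: the seven-membered acetal ring is made first and is then contracted to the oxolane; no other ring is built.

Oxolane numbering used below: O1, C2 (aryl), C3 (CHO or CH2OH), C4 (aroyl), C5 (CH2). The target is (2S,3R,4S), with all three substituents mutually trans.

The phosphoric acid enantiomer used is the one that delivers the 2S series; the sense of induction cannot be predicted with confidence, and a calibration run settles the choice.

**Step 1**
Reactants: 1 catechol
Product: 3 2-methoxyphenyl acetate, via guaiacol 2 (not isolated)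
Conditions: 1 (1.5 equiv), K2CO3 (1.0 equiv), MeI (1.0 equiv), acetone, 56 °C; then Ac2O, 4-(dimethylamino)pyridine (2 mol%), rt
Reagents that add atoms: iodomethane (CI); acetic anhydride (CC(=O)OC(C)=O)
Why: Williamson mono-O-methylation with limiting MeI, then O-acetylation in the same flask, so that OMe becomes the dominant director in the next two steps; no stereocentre.

**Step 2**
Reactants: 3 2-methoxyphenyl acetate
Product: 5 3-acetoxy-4-methoxybenzaldehyde, via chloro(methoxy)methyl arene 4 (not isolated)
Conditions: Cl2CHOMe, TiCl4, CH2Cl2, 0 °C; then H2O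
Reagents that add atoms: dichloromethyl methyl ether (COC(Cl)Cl); water (O)
Why: Rieche formylation (Friedel–Crafts type) enters para to the strongly donating OMe, because the acetoxy group is a much weaker donor; no stereocentre.

**Step 3**
Reactants: 3 2-methoxyphenyl acetate
Product: 6 5-iodo-2-methoxyphenyl acetate
Conditions: NIS, CF3CO2H (cat.), MeCN, rt
Reagents that add atoms: N-iodosuccinimide (O=C1CCC(=O)N1I)
Why: Electrophilic aromatic iodination, para to OMe for the same electronic reason; no stereocentre.

**Step 4**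
Reactants: 5 3-acetoxy-4-methoxybenzaldehyde; 7 (Z)-but-2-ene-1,4-diol
Product: 8 2-(3-acetoxy-4-methoxyphenyl)-4,7-dihydro-1,3-dioxepin
Conditions: pyridinium p-toluenesulfonate (5 mol%), PhH, reflux, Dean–Stark
Reagents that add atoms: none
Why: Acid-catalysed acetalisation with azeotropic water removal; the cis-diol closes the seven-membered ring, the weak acid spares the aryl acetate, and the product is achiral.

**Step 5**
Reactants: 8 2-(3-acetoxy-4-methoxyphenyl)-4,7-dihydro-1,3-dioxepin; 6 5-iodo-2-methoxyphenyl acetate (1.5 equiv)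
Product: 9 2-(3-acetoxy-4-methoxyphenyl)-5-(3-acetoxy-4-methoxybenzoyl)-4,5-dihydro-1,3-dioxepin (racemic cis/trans mixture)
Conditions: Pd(OAc)2 (5 mol%), di(1-adamantyl)-n-butylphosphine (10 mol%), CO (1 atm), NaHCO3 (2 equiv), 1,4-dioxane, 80 °C
Reagents that add atoms: carbon monoxide ([C-]#[O+])
Why: Carbonylative Heck (acyl-Heck) reaction: the C–I bond adds to zerovalent palladium, CO inserts, the acyl–palladium adds syn across the symmetric cis-alkene, and syn β-hydride elimination is only possible toward the OCH2 carbon, which leaves the enol ether; the new centre is formed unselectively, which is harmless because the acetal carbon is ionised and the acyl-bearing carbon is equilibrated in step 6.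

**Step 6**
Reactants: 9 2-(3-acetoxy-4-methoxyphenyl)-5-(3-acetoxy-4-methoxybenzoyl)-4,5-dihydro-1,3-dioxepin
Product: 11 (2S,3S,4S)-4-(3-acetoxy-4-methoxybenzoyl)-2-(3-acetoxy-4-methoxyphenyl)oxolane-3-carbaldehyde, via 2S aldehyde epimer mixture 10 (not isolated)
Conditions: TRIP [3,3'-bis(2,4,6-triisopropylphenyl)-1,1'-binaphthyl-2,2'-diyl hydrogen phosphate] (5 mol%, enantiomer chosen to give the 2S product), 5 Å MS, PhMe, −30 → 0 °C; then 1,8-diazabicyclo[5.4.0]undec-7-ene (DBU, 10 mol%), rt
Reagents that add atoms: none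
Why: Proposed new method: a catalytic enantioselective, stereoconvergent ring contraction (ionic 1,3 O-to-C shift, Petasis–Ferrier type) of a 5-acyl vinyl acetal, in which the phosphoric acid protonates the enol-ether oxygen, the C2–O bond ionises to a para-methoxy-stabilised oxocarbenium ion paired with the chiral phosphate while the released Z-enol is hydrogen-bonded to the same anion, and the enol carbon closes on one face of the cation to form the C2–C3 bond and set C2 as S whatever the configuration at the acyl-bearing carbon (the acetal centre is erased on ionisation), after which DBU equilibrates the two α-carbonyl centres C3 and C4 to the all-trans isomer; the closest known reaction type is the Lewis-acid-mediated ring contraction of 4,5-dihydro-1,3-dioxepins to oxolane-3-carbaldehydes together with chiral-phosphoric-acid Petasis–Ferrier-type rearrangements, neither shown on a 5-acyl substrate nor as a convergent process from a four-stereoisomer mixture.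

**Step 7**
Reactants: 11 (2S,3S,4S)-4-(3-acetoxy-4-methoxybenzoyl)-2-(3-acetoxy-4-methoxyphenyl)oxolane-3-carbaldehyde
Product: 13 (2S,3R,4S)-2-(3-hydroxy-4-methoxyphenyl)-4-(3-hydroxy-4-methoxybenzoyl)-3-(hydroxymethyl)oxolane, via primary alcohol diacetate 12 (not isolated)
Conditions: NaBH4 (0.3 equiv), CH2Cl2/MeOH, −78 → −40 °C; then K2CO3 (0.2 equiv), MeOH, 0 °C → rt; aq. NH4Cl
Reagents that add atoms: none
Why: Chemoselective borohydride reduction of the aldehyde in the presence of the hindered, electron-rich aryl ketone, then base-catalysed methanolysis (transesterification) of both aryl acetates; the reduction freezes C3, and C4 stays trans under the basic conditions because that is its thermodynamic configuration.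

**Compound list**
1 | catechol (benzene-1,2-diol) | Oc1ccccc1O | starting material
2 | guaiacol (2-methoxyphenol) | COc1ccccc1O | intermediate
3 | 2-methoxyphenyl acetate | COc1ccccc1OC(C)=O | intermediate
4 | 5-[chloro(methoxy)methyl]-2-methoxyphenyl acetate | COc1ccc(C(Cl)OC)cc1OC(C)=O | intermediate
5 | 3-acetoxy-4-methoxybenzaldehyde | COc1ccc(C=O)cc1OC(C)=O | intermediate
6 | 5-iodo-2-methoxyphenyl acetate | COc1ccc(I)cc1OC(C)=O | intermediate
7 | (Z)-but-2-ene-1,4-diol | OC/C=C\CO | starting material
8 | 2-(3-acetoxy-4-methoxyphenyl)-4,7-dihydro-1,3-dioxepin | COc1ccc(C2OCC=CCO2)cc1OC(C)=O | intermediate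
9 | 2-(3-acetoxy-4-methoxyphenyl)-5-(3-acetoxy-4-methoxybenzoyl)-4,5-dihydro-1,3-dioxepin (racemic cis/trans mixture) | COc1ccc(C2OCC(C(=O)c3ccc(OC)c(OC(C)=O)c3)C=CO2)cc1OC(C)=O | intermediate
10 | (2S)-4-(3-acetoxy-4-methoxybenzoyl)-2-(3-acetoxy-4-methoxyphenyl)oxolane-3-carbaldehyde (C3/C4 epimer mixture) | COc1ccc(C(=O)C2CO[C@H](c3ccc(OC)c(OC(C)=O)c3)C2C=O)cc1OC(C)=O | intermediate
11 | (2S,3S,4S)-4-(3-acetoxy-4-methoxybenzoyl)-2-(3-acetoxy-4-methoxyphenyl)oxolane-3-carbaldehyde (all-trans) | COc1ccc(C(=O)[C@@H]2CO[C@H](c3ccc(OC)c(OC(C)=O)c3)[C@H]2C=O)cc1OC(C)=O | intermediate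
12 | (2S,3R,4S)-2-(3-acetoxy-4-methoxyphenyl)-4-(3-acetoxy-4-methoxybenzoyl)-3-(hydroxymethyl)oxolane | COc1ccc(C(=O)[C@@H]2CO[C@H](c3ccc(OC)c(OC(C)=O)c3)[C@H]2CO)cc1OC(C)=O | intermediate
13 | (2S,3R,4S)-2-(3-hydroxy-4-methoxyphenyl)-4-(3-hydroxy-4-methoxybenzoyl)-3-(hydroxymethyl)oxolane, CNP0234761.1 | COc1ccc(C(=O)[C@@H]2CO[C@H](c3ccc(OC)c(O)c3)[C@H]2CO)cc1O | target

**Step count and risks**
Total step count: 7 (the one-flask sequences of steps 1, 6 and 7 count as one step each).
Longest linear sequence: 6 steps (1 → 2 → 4 → 5 → 6 → 7); step 3 is a one-step side branch.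

The three steps most likely to fail:

Step 5. Carbonylative Heck coupling is established for styrenes and similar alkenes but not for this ring. Insertion of the acyl–palladium species into an unactivated cyclic alkene may be slow, and the β,γ-unsaturated ketone 9 may drift into conjugation. The fallback sets out from 3 and 8 and comes back to the route at 12. The aroyl group is carried as a 1-arylvinyl group and installed by an ordinary Heck reaction of an alkenyl triflate, a reaction class that is established for this ring. Friedel–Crafts acetylation of 3 (AcCl, AlCl3, CH2Cl2, 0 °C) gives 5-acetyl-2-methoxyphenyl acetate F1. Tf2O with 2,6-di-tert-butyl-4-methylpyridine converts it into 1-(3-acetoxy-4-methoxyphenyl)vinyl trifluoromethanesulfonate F2. Heck coupling of F2 with 8 (Pd(OAc)2, PPh3, i-Pr2NEt, DMF, 60 °C) gives 2-(3-acetoxy-4-methoxyphenyl)-5-[1-(3-acetoxy-4-methoxyphenyl)vinyl]-4,5-dihydro-1,3-dioxepin F3, which has no acidic α-hydrogen and cannot conjugate. F3 is taken through the conditions of step 6 to (2S,3S)-2-(3-acetoxy-4-methoxyphenyl)-4-[1-(3-acetoxy-4-methoxyphenyl)vinyl]oxolane-3-carbaldehyde F4 (both C4 epimers). NaBH4 then gives (2S,3R)-2-(3-acetoxy-4-methoxyphenyl)-4-[1-(3-acetoxy-4-methoxyphenyl)vinyl]-3-(hydroxymethyl)oxolane F5, from which any 2,3-cis material is removed by chromatography. Lemieux–Johnson cleavage of the 1,1-disubstituted alkene (OsO4 cat., NaIO4, 2,6-lutidine, dioxane/H2O) unveils the ketone and gives 12 with its C4 epimer; C4 settles trans in the carbonate stage of step 7.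

Step 6. This is the new step. Enantiocontrol may be incomplete when the acyl-bearing centre of the substrate is mismatched with the catalyst, and the 1,4-keto aldehyde can dehydrate to a furan under acid. Base-induced loss of the C2 configuration is not expected, since ring opening by β-elimination would be a retro-5-endo-trig process. The fallback uses known chemistry, sets out from 9 and comes back at 11. The ring contraction is run with an achiral Lewis acid, the established mode for 4,5-dihydro-1,3-dioxepins (TMSOTf 10 mol%, CH2Cl2, −78 → −20 °C; then DBU). This gives 11 as the racemate, that is together with its mirror image (2R,3R,4R)-4-(3-acetoxy-4-methoxybenzoyl)-2-(3-acetoxy-4-methoxyphenyl)oxolane-3-carbaldehyde F6. Preparative chromatography on a chiral stationary phase removes F6 and leaves 11.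

Step 7. The aryl ketone may be reduced alongside the aldehyde. The fallback sets out from 11 and comes back at 12. Both carbonyl groups are reduced on purpose (NaBH4 2 equiv, THF/MeOH, 0 °C) to (2S,3R,4S)-2-(3-acetoxy-4-methoxyphenyl)-4-[(3-acetoxy-4-methoxyphenyl)(hydroxy)methyl]-3-(hydroxymethyl)oxolane F7 (both carbinol epimers). Activated MnO2 (CH2Cl2, rt) then re-oxidises only the benzylic secondary alcohol and leaves the primary alcohol, which gives 12; this is deacetylated with K2CO3/MeOH as in step 7.

**Further compounds**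
F1 | step 5 | 5-acetyl-2-methoxyphenyl acetate | COc1ccc(C(C)=O)cc1OC(C)=O
F2 | step 5 | 1-(3-acetoxy-4-methoxyphenyl)vinyl trifluoromethanesulfonate | COc1ccc(C(=C)OS(=O)(=O)C(F)(F)F)cc1OC(C)=O
F3 | step 5 | 2-(3-acetoxy-4-methoxyphenyl)-5-[1-(3-acetoxy-4-methoxyphenyl)vinyl]-4,5-dihydro-1,3-dioxepin (racemic cis/trans mixture) | COc1ccc(C2OCC(C(=C)c3ccc(OC)c(OC(C)=O)c3)C=CO2)cc1OC(C)=O
F4 | step 5 | (2S,3S)-2-(3-acetoxy-4-methoxyphenyl)-4-[1-(3-acetoxy-4-methoxyphenyl)vinyl]oxolane-3-carbaldehyde (C4 epimers) | COc1ccc(C(=C)C2CO[C@H](c3ccc(OC)c(OC(C)=O)c3)[C@H]2C=O)cc1OC(C)=O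
F5 | step 5 | (2S,3R)-2-(3-acetoxy-4-methoxyphenyl)-4-[1-(3-acetoxy-4-methoxyphenyl)vinyl]-3-(hydroxymethyl)oxolane (C4 epimers) | COc1ccc(C(=C)C2CO[C@H](c3ccc(OC)c(OC(C)=O)c3)[C@H]2CO)cc1OC(C)=O
F6 | step 6 | (2R,3R,4R)-4-(3-acetoxy-4-methoxybenzoyl)-2-(3-acetoxy-4-methoxyphenyl)oxolane-3-carbaldehyde | COc1ccc(C(=O)[C@H]2CO[C@@H](c3ccc(OC)c(OC(C)=O)c3)[C@@H]2C=O)cc1OC(C)=O
F7 | step 7 | (2S,3R,4S)-2-(3-acetoxy-4-methoxyphenyl)-4-[(3-acetoxy-4-methoxyphenyl)(hydroxy)methyl]-3-(hydroxymethyl)oxolane (carbinol epimers) | COc1ccc(C(O)[C@@H]2CO[C@H](c3ccc(OC)c(OC(C)=O)c3)[C@H]2CO)cc1OC(C)=O
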